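**Retrosynthetic overview**
1. Target 33 ⇒ lutein 31 + two myristoyl chloride 32 (O-acylation last).
2. Lutein 31 ⇒ Wittig at C15=C15' between the ring A C20 phosphonium salt 15 and the ring B C20 aldehyde 28.
3. The ring A half rests on the C6–C7 single bond between two sp2 carbons (carotenoid numbering). C6 is the carbonyl carbon of a 2,2,6-trimethylcyclohexanone whose quaternary C1 allows enolisation only toward C5. Enol triflate 4 and bromotetraenoate 11, both electrophiles, are therefore joined reductively (Ni/Pd/Zn) to retinoate 12.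
4. The ring B half comes from racemic α-ionone: C2 extension, allylic oxidation at C3', reduction trans to the C6' chain, resolution as a diastereomeric ester, then C5 extension.
5. No ring is formed: ring A is taken from actinol and ring B from α-ionone.

Key step: step 6

Remark 1: the ring B half is carried as the aldehyde and the ring A half as the phosphonium salt, because the allylic C3' oxygen of ring B would ionise under the acid needed to make a phosphonium salt.
Remark 2: α-ionone is used as the racemate; 16, 19 and 20 are racemic, 21 is the racemic trans alcohol (its SMILES shows the 3R,6R enantiomer), and the enantiomers are parted in step 13.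

**Route**

Step 1
Reactants: 1 (4R,6R)-4-hydroxy-2,2,6-trimethylcyclohexanone (actinol)
Product: 2 (4R,6R)-4-(tert-butyldimethylsilyloxy)-2,2,6-trimethylcyclohexanone
Conditions: TBSCl, imidazole, DMF, rt
Reagents that add atoms: tert-butyldimethylsilyl chloride, CC(C)(C)[Si](C)(C)Cl
Why: Imidazole-promoted silyl ether formation masks the secondary hydroxyl before enolate chemistry and touches neither stereocentre.

Step 2
Reactants: 2 (4R,6R)-4-(tert-butyldimethylsilyloxy)-2,2,6-trimethylcyclohexanone
Product: 4 (4R)-4-(tert-butyldimethylsilyloxy)-2,6,6-trimethylcyclohex-1-en-1-yl trifluoromethanesulfonate, via lithium enolate 3 (not isolated)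
Conditions: LiN(i-Pr)2, THF, −78 to 0 °C; PhNTf2, −78 °C to rt
Reagents that add atoms: N-phenylbis(trifluoromethanesulfonimide), O=S(=O)(N(c1ccccc1)S(=O)(=O)C(F)(F)F)C(F)(F)F
Why: Enol triflate formation: deprotonation can occur only at the methyl-bearing α-carbon because the other α-carbon is quaternary, so O-sulfonylation of the single enolate places the tetrasubstituted alkene; that α-stereocentre is erased by design and the silyloxy centre is untouched.

Step 3
Reactants: 5 (E)-3-methylpent-2-en-4-yn-1-ol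
Product: 7 (2E,4E)-5-bromo-3-methylpenta-2,4-dien-1-ol, via alkenylzirconium alkoxide 6 (not isolated)
Conditions: Cp2Zr(H)Cl (2.2 equiv), THF, rt, dark; NBS, 0 °C
Reagents that add atoms: N-bromosuccinimide, O=C1CCC(=O)N1Br
Why: Hydrozirconation of the terminal alkyne is a syn addition that places zirconium on the terminal carbon, and bromodezirconation proceeds with retention, so the E-bromoalkene should result; the first equivalent of Cp2Zr(H)Cl is consumed by the hydroxyl.

Step 4
Reactants: 7 (2E,4E)-5-bromo-3-methylpenta-2,4-dien-1-ol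
Product: 8 (2E,4E)-5-bromo-3-methylpenta-2,4-dienal
Conditions: MnO2, CH2Cl2, rt
Reagents that add atoms: none
Why: MnO2 oxidation of a primary allylic alcohol stops at the aldehyde and leaves the alkenyl bromide and both E alkenes alone.

Step 5
Reactants: 8 (2E,4E)-5-bromo-3-methylpenta-2,4-dienal; 9 ethyl (E)-4-(diethoxyphosphoryl)-3-methylbut-2-enoate
Product: 11 ethyl (2E,4E,6E,8E)-9-bromo-3,7-dimethylnona-2,4,6,8-tetraenoate, via lithiated phosphonate 10 (not isolated)
Conditions: n-BuLi, DMPU, THF, −78 °C; then 8, −78 to −20 °C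
Reagents that add atoms: none
Why: Horner–Wadsworth–Emmons olefination through the carbon next to phosphorus should give the new disubstituted alkene E, DMPU at low temperature keeping the trisubstituted enoate E; a minor 2Z isomer would be removed by chromatography.

Step 6
Reactants: 4 (4R)-4-(tert-butyldimethylsilyloxy)-2,6,6-trimethylcyclohex-1-en-1-yl trifluoromethanesulfonate; 11 ethyl (2E,4E,6E,8E)-9-bromo-3,7-dimethylnona-2,4,6,8-tetraenoate (slight excess)
Product: 12 ethyl (3R)-3-(tert-butyldimethylsilyloxy)retinoate (all-E)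
Conditions: NiBr2(dme) (5 mol%), 4,4'-di-tert-butyl-2,2'-bipyridine (5 mol%), PdCl2 (5 mol%), 1,3-bis(diphenylphosphino)propane (5 mol%), Zn powder (2 equiv), KF, DMF, 40 °C
Reagents that add atoms: none
Why: Zerovalent palladium on the bisphosphine should insert into the C6–OTf bond of 4 while zerovalent nickel on the bipyridine takes the C7–Br bond of 11; the alkenyl group then passes from nickel to palladium and reductive elimination forms the C6–C7 bond, Zn returning both metals to the zerovalent state. The closest known reaction type is the multimetallic Ni/Pd cross-electrophile coupling of alkenyl triflates with alkenyl bromides to substituted 1,3-dienes. No ring is closed and no stereocentre is made; the C3 silyloxy centre is remote, and the E geometry of C7=C8 is carried over from 11 because each organometallic event at sp2 carbon proceeds with retention. The step needs cross-coupling over homo-coupling, which rests on the preference of the phosphine–palladium catalyst for the triflate and of the bipyridine–nickel catalyst for the bromide. The triflate, flanked by the C1 gem-dimethyl group and the C5 methyl group, cannot dimerise, and the slight excess of 11 covers loss to its dimer. The tetrasubstituted C5=C6 alkene is already fixed by the enol triflate, so no regiochemical question arises.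

Step 7
Reactants: 12 ethyl (3R)-3-(tert-butyldimethylsilyloxy)retinoate
Product: 13 ethyl (3R)-3-hydroxyretinoate
Conditions: Bu4NF, THF, 0 °C to rt
Reagents that add atoms: none
Why: Fluoride-driven silyl ether cleavage leaves the conjugated ester and polyene untouched and retains C3 because the C–O bond is not broken.

Step 8
Reactants: 13 ethyl (3R)-3-hydroxyretinoate
Product: 14 (3R)-3-hydroxyretinol
Conditions: i-Bu2AlH (3.5 equiv), THF, −78 to 0 °C; aq. potassium sodium tartrate
Reagents that add atoms: none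
Why: i-Bu2AlH reduction of the conjugated ester gives the primary allylic alcohol by 1,2-addition without touching the polyene.

Step 9
Reactants: 14 (3R)-3-hydroxyretinol
Product: 15 [(3R)-3-hydroxyretinyl]triphenylphosphonium bromide
Conditions: PPh3·HBr, MeOH, 0 °C to rt
Reagents that add atoms: triphenylphosphine hydrobromide, Br.c1ccc(cc1)P(c1ccccc1)c1ccccc1
Why: Phosphonium salt formation from an allylic alcohol: acid ionises the primary polyenylic alcohol to a delocalised cation that triphenylphosphine traps at the terminal carbon, while the secondary non-allylic C3 hydroxyl does not ionise.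

Step 10
Reactants: 16 (±)-(E)-α-ionone; 17 diethyl (cyanomethyl)phosphonate
Product: 19 (±)-(2E,4E)-3-methyl-5-(2,6,6-trimethylcyclohex-2-en-1-yl)penta-2,4-dienenitrile, via sodium phosphonate carbanion 18 (not isolated)
Conditions: NaH, THF, 0 °C; then 16, rt
Reagents that add atoms: none
Why: Horner–Wadsworth–Emmons olefination of the methyl ketone extends the chain by two carbons with the E isomer of the new trisubstituted alkene favoured; the minor Z isomer would be removed by chromatography.

Step 11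
Reactants: 19 (±)-(2E,4E)-3-methyl-5-(2,6,6-trimethylcyclohex-2-en-1-yl)penta-2,4-dienenitrile
Product: 20 (±)-(2E,4E)-3-methyl-5-(2,6,6-trimethyl-4-oxocyclohex-2-en-1-yl)penta-2,4-dienenitrile
Conditions: t-BuOOH (70% aq.), Rh2(cap)4 (1 mol%, cap = caprolactamate), K2CO3, CH2Cl2, rt
Reagents that add atoms: tert-butyl hydroperoxide, CC(C)(C)OO
Why: Radical allylic C–H oxidation by tert-butylperoxyl should convert the only secondary allylic CH2 (C3, next to the C4=C5 alkene) into the enone, the tertiary C6–H being shielded by the gem-dimethyl and C5 methyl groups.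

Step 12
Reactants: 20 (±)-(2E,4E)-3-methyl-5-(2,6,6-trimethyl-4-oxocyclohex-2-en-1-yl)penta-2,4-dienenitrile
Product: 21 rac-(2E,4E)-5-[(1R,4R)-4-hydroxy-2,6,6-trimethylcyclohex-2-en-1-yl]-3-methylpenta-2,4-dienenitrile (trans)
Conditions: LiBH(s-Bu)3 (1.1 equiv), THF, −78 °C; H2O
Reagents that add atoms: none
Why: 1,2-Reduction of the β,β-disubstituted enone by the bulky hydride should occur from the face opposite the axial C1 methyl, which is the face bearing the pseudoaxial C6 chain, so the C3 hydroxyl is set trans to the chain by substrate control; the minor cis alcohol would be removed by chromatography.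

Step 13
Reactants: 21 rac-(2E,4E)-5-[(1R,4R)-4-hydroxy-2,6,6-trimethylcyclohex-2-en-1-yl]-3-methylpenta-2,4-dienenitrile
Product: 22 (1R,4R)-4-[(1E,3E)-4-cyano-3-methylbuta-1,3-dien-1-yl]-3,5,5-trimethylcyclohex-2-en-1-yl (2S)-2-methoxy-2-phenylacetate
Conditions: (S)-O-methylmandelic acid, DCC, DMAP (cat.), CH2Cl2, 0 °C; chromatographic separation of the two diastereomers
Reagents that add atoms: (S)-2-methoxy-2-phenylacetic acid, CO[C@H](C(=O)O)c1ccccc1
Why: Steglich esterification with the enantiopure acid turns the two enantiomers into diastereomeric esters that are parted by chromatography (classical resolution), no ring stereocentre being touched; the (3R,6R) ester is to be assigned by X-ray analysis or chemical correlation.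

Step 14
Reactants: 22 (1R,4R)-4-[(1E,3E)-4-cyano-3-methylbuta-1,3-dien-1-yl]-3,5,5-trimethylcyclohex-2-en-1-yl (2S)-2-methoxy-2-phenylacetate
Product: 24 (2E,4E)-5-[(1R,4R)-4-hydroxy-2,6,6-trimethylcyclohex-2-en-1-yl]-3-methylpenta-2,4-dienal, via N-aluminio imine 23 (not isolated)
Conditions: i-Bu2AlH (4.5 equiv), CH2Cl2, −78 to −40 °C; wet SiO2
Reagents that add atoms: water, O
Why: Nitrile-to-aldehyde reduction: i-Bu2AlH adds once to the nitrile to give an imine that is hydrolysed on wet SiO2, and the same reagent cleaves the mandelate ester reductively at the acyl carbon, so both ring centres are retained.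

Step 15
Reactants: 24 (2E,4E)-5-[(1R,4R)-4-hydroxy-2,6,6-trimethylcyclohex-2-en-1-yl]-3-methylpenta-2,4-dienal; 9 ethyl (E)-4-(diethoxyphosphoryl)-3-methylbut-2-enoate
Product: 26 ethyl (2E,4E,6E,8E)-9-[(1R,4R)-4-hydroxy-2,6,6-trimethylcyclohex-2-en-1-yl]-3,7-dimethylnona-2,4,6,8-tetraenoate, via sodiated phosphonocrotonate 25 (not isolated)
Conditions: 9 (2.1 equiv), NaN(SiMe3)2 (2.0 equiv), THF, −78 °C; then 24, −78 to 0 °C
Reagents that add atoms: none
Why: Horner–Wadsworth–Emmons olefination in which the sodium phosphonate carbanion, made with a non-nucleophilic amide base so that no alkyllithium meets the hydroxy aldehyde, adds through the carbon next to phosphorus and should give the new C11=C12 alkene E; the slight excess of phosphonate over base leaves no free amide to touch C6–H, the excess of anion covers any proton exchange with the free hydroxyl, and a minor 13Z isomer would be removed by chromatography.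

Step 16
Reactants: 26 ethyl (2E,4E,6E,8E)-9-[(1R,4R)-4-hydroxy-2,6,6-trimethylcyclohex-2-en-1-yl]-3,7-dimethylnona-2,4,6,8-tetraenoate
Product: 27 (2E,4E,6E,8E)-9-[(1R,4R)-4-hydroxy-2,6,6-trimethylcyclohex-2-en-1-yl]-3,7-dimethylnona-2,4,6,8-tetraen-1-ol
Conditions: i-Bu2AlH (3.5 equiv), THF, −78 °C; aq. potassium sodium tartrate
Reagents that add atoms: none
Why: i-Bu2AlH 1,2-reduction of the conjugated ester gives the primary allylic alcohol, the free ring hydroxyl only consuming one extra equivalent of hydride.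

Step 17
Reactants: 27 (2E,4E,6E,8E)-9-[(1R,4R)-4-hydroxy-2,6,6-trimethylcyclohex-2-en-1-yl]-3,7-dimethylnona-2,4,6,8-tetraen-1-ol
Product: 28 (2E,4E,6E,8E)-9-[(1R,4R)-4-hydroxy-2,6,6-trimethylcyclohex-2-en-1-yl]-3,7-dimethylnona-2,4,6,8-tetraenal
Conditions: TEMPO (10 mol%), PhI(OAc)2 (1.1 equiv), CH2Cl2, 0 °C to rt
Reagents that add atoms: none
Why: Oxoammonium (TEMPO/PhI(OAc)2) oxidation is strongly biased toward the unhindered primary polyenylic alcohol over the secondary ring alcohol next to the C1 gem-dimethyl group, and it uses no acid strong enough to ionise the allylic C3–OH.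

Step 18
Reactants: 15 [(3R)-3-hydroxyretinyl]triphenylphosphonium bromide; 28 (2E,4E,6E,8E)-9-[(1R,4R)-4-hydroxy-2,6,6-trimethylcyclohex-2-en-1-yl]-3,7-dimethylnona-2,4,6,8-tetraenal
Product: 31 (3R,3'R,6'R)-β,ε-carotene-3,3'-diol (all-E lutein), via phosphorus ylide 29 (not isolated), via 15-cis lutein 30 (not isolated)
Conditions: NaOMe, MeOH/CH2Cl2, −10 °C to rt; then heptane/EtOH, reflux, N2, dark; crystallisation
Reagents that add atoms: none
Why: Wittig olefination of the polyenyl ylide with the polyenal forms the central C15=C15' alkene as an E/Z mixture, and the 15-cis isomer should relax thermally to all-E on heating; no stereocentre is involved and C6'–H is too weakly acidic for methoxide at these temperatures.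

Step 19
Reactants: 31 (3R,3'R,6'R)-β,ε-carotene-3,3'-diol; 32 myristoyl chloride (2.5 equiv)
Product: 33 (3R,3'R,6'R)-β,ε-carotene-3,3'-diyl ditetradecanoate (lutein dimyristate)
Conditions: pyridine, DMAP (cat.), CH2Cl2, 0 °C to rt
Reagents that add atoms: none
Why: DMAP-catalysed O-acylation of both secondary hydroxyls with the acid chloride proceeds with retention at C3 and C3', and the basic medium avoids ionisation at the allylic C3' position.

**Compound list**
1 | (4R,6R)-4-hydroxy-2,2,6-trimethylcyclohexanone (actinol) | O[C@@H]1C[C@@H](C)C(=O)C(C)(C)C1 | starting material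
2 | (4R,6R)-4-(tert-butyldimethylsilyloxy)-2,2,6-trimethylcyclohexanone | CC(C)(C)[Si](C)(C)O[C@@H]1C[C@@H](C)C(=O)C(C)(C)C1 | intermediate
3 | lithium (4R)-4-(tert-butyldimethylsilyloxy)-2,6,6-trimethylcyclohex-1-en-1-olate | CC(C)(C)[Si](C)(C)O[C@@H]1CC(C)=C([O-])C(C)(C)C1.[Li+] | intermediate (not isolated)
4 | (4R)-4-(tert-butyldimethylsilyloxy)-2,6,6-trimethylcyclohex-1-en-1-yl trifluoromethanesulfonate | CC(C)(C)[Si](C)(C)O[C@@H]1CC(C)=C(OS(=O)(=O)C(F)(F)F)C(C)(C)C1 | intermediate
5 | (E)-3-methylpent-2-en-4-yn-1-ol | C#C/C(C)=C/CO | starting material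
6 | chlorobis(cyclopentadienyl)zirconium (1E,3E)-alkenyl species of 5, O-zirconated | Cl[Zr](C1C=CC=C1)(C1C=CC=C1)/C=C/C(C)=C/CO[Zr](Cl)(C1C=CC=C1)C1C=CC=C1 | intermediate (not isolated)
7 | (2E,4E)-5-bromo-3-methylpenta-2,4-dien-1-ol | Br/C=C/C(C)=C/CO | intermediate
8 | (2E,4E)-5-bromo-3-methylpenta-2,4-dienal | Br/C=C/C(C)=C/C=O | intermediate
9 | ethyl (E)-4-(diethoxyphosphoryl)-3-methylbut-2-enoate | CCOC(=O)/C=C(\C)CP(=O)(OCC)OCC | starting material
10 | lithium salt of the carbanion of 9 | CCOC(=O)/C=C(\C)[CH-]P(=O)(OCC)OCC.[Li+] | intermediate (not isolated)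
11 | ethyl (2E,4E,6E,8E)-9-bromo-3,7-dimethylnona-2,4,6,8-tetraenoate | Br/C=C/C(C)=C/C=C/C(C)=C/C(=O)OCC | intermediate
12 | ethyl (3R)-3-(tert-butyldimethylsilyloxy)retinoate (all-E) | CC(C)(C)[Si](C)(C)O[C@@H]1CC(C)=C(/C=C/C(C)=C/C=C/C(C)=C/C(=O)OCC)C(C)(C)C1 | intermediate
13 | ethyl (3R)-3-hydroxyretinoate | O[C@@H]1CC(C)=C(/C=C/C(C)=C/C=C/C(C)=C/C(=O)OCC)C(C)(C)C1 | intermediate
14 | (3R)-3-hydroxyretinol | O[C@@H]1CC(C)=C(/C=C/C(C)=C/C=C/C(C)=C/CO)C(C)(C)C1 | intermediate
15 | [(3R)-3-hydroxyretinyl]triphenylphosphonium bromide | O[C@@H]1CC(C)=C(/C=C/C(C)=C/C=C/C(C)=C/C[P+](c2ccccc2)(c2ccccc2)c2ccccc2)C(C)(C)C1.[Br-] | intermediate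
16 | (±)-(E)-α-ionone | CC(=O)/C=C/C1C(C)=CCCC1(C)C | starting material
17 | diethyl (cyanomethyl)phosphonate | CCOP(=O)(CC#N)OCC | starting material
18 | sodium salt of the carbanion of 17 | N#C[CH-]P(=O)(OCC)OCC.[Na+] | intermediate (not isolated)
19 | (±)-(2E,4E)-3-methyl-5-(2,6,6-trimethylcyclohex-2-en-1-yl)penta-2,4-dienenitrile | N#C/C=C(C)/C=C/C1C(C)=CCCC1(C)C | intermediate
20 | (±)-(2E,4E)-3-methyl-5-(2,6,6-trimethyl-4-oxocyclohex-2-en-1-yl)penta-2,4-dienenitrile | N#C/C=C(C)/C=C/C1C(C)=CC(=O)CC1(C)C | intermediate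
21 | rac-(2E,4E)-5-[(1R,4R)-4-hydroxy-2,6,6-trimethylcyclohex-2-en-1-yl]-3-methylpenta-2,4-dienenitrile (trans racemate; 3R,6R enantiomer drawn) | N#C/C=C(C)/C=C/[C@H]1C(C)=C[C@H](O)CC1(C)C | intermediate
22 | (1R,4R)-4-[(1E,3E)-4-cyano-3-methylbuta-1,3-dien-1-yl]-3,5,5-trimethylcyclohex-2-en-1-yl (2S)-2-methoxy-2-phenylacetate | N#C/C=C(C)/C=C/[C@H]1C(C)=C[C@H](OC(=O)[C@@H](OC)c2ccccc2)CC1(C)C | intermediate
23 | N-(diisobutylaluminio) imine of 24, O-aluminated | CC(C)C[Al](CC(C)C)N=C/C=C(C)/C=C/[C@H]1C(C)=C[C@H](O[Al](CC(C)C)CC(C)C)CC1(C)C | intermediate (not isolated)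
24 | (2E,4E)-5-[(1R,4R)-4-hydroxy-2,6,6-trimethylcyclohex-2-en-1-yl]-3-methylpenta-2,4-dienal | O=C/C=C(C)/C=C/[C@H]1C(C)=C[C@H](O)CC1(C)C | intermediate
25 | sodium salt of the carbanion of 9 | CCOC(=O)/C=C(\C)[CH-]P(=O)(OCC)OCC.[Na+] | intermediate (not isolated)
26 | ethyl (2E,4E,6E,8E)-9-[(1R,4R)-4-hydroxy-2,6,6-trimethylcyclohex-2-en-1-yl]-3,7-dimethylnona-2,4,6,8-tetraenoate | CCOC(=O)/C=C(C)/C=C/C=C(C)/C=C/[C@H]1C(C)=C[C@H](O)CC1(C)C | intermediate
27 | (2E,4E,6E,8E)-9-[(1R,4R)-4-hydroxy-2,6,6-trimethylcyclohex-2-en-1-yl]-3,7-dimethylnona-2,4,6,8-tetraen-1-ol | OC/C=C(C)/C=C/C=C(C)/C=C/[C@H]1C(C)=C[C@H](O)CC1(C)C | intermediate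
28 | (2E,4E,6E,8E)-9-[(1R,4R)-4-hydroxy-2,6,6-trimethylcyclohex-2-en-1-yl]-3,7-dimethylnona-2,4,6,8-tetraenal | O=C/C=C(C)/C=C/C=C(C)/C=C/[C@H]1C(C)=C[C@H](O)CC1(C)C | intermediate
29 | [(3R)-3-hydroxyretinylidene]triphenylphosphorane | O[C@@H]1CC(C)=C(/C=C/C(C)=C/C=C/C(C)=C/C=P(c2ccccc2)(c2ccccc2)c2ccccc2)C(C)(C)C1 | intermediate (not isolated)
30 | (15Z,3R,3'R,6'R)-β,ε-carotene-3,3'-diol | O[C@@H]1CC(C)=C(/C=C/C(C)=C/C=C/C(C)=C/C=C\C=C(C)\C=C\C=C(C)\C=C\[C@H]2C(C)=C[C@H](O)CC2(C)C)C(C)(C)C1 | intermediate (not isolated)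
31 | (3R,3'R,6'R)-β,ε-carotene-3,3'-diol (lutein) | O[C@@H]1CC(C)=C(/C=C/C(C)=C/C=C/C(C)=C/C=C/C=C(C)/C=C/C=C(C)/C=C/[C@H]2C(C)=C[C@H](O)CC2(C)C)C(C)(C)C1 | intermediate
32 | myristoyl chloride | CCCCCCCCCCCCCC(=O)Cl | starting material
33 | lutein dimyristate | CCCCCCCCCCCCCC(=O)O[C@@H]1CC(C)=C(/C=C/C(C)=C/C=C/C(C)=C/C=C/C=C(C)/C=C/C=C(C)/C=C/[C@H]2C(C)=C[C@H](OC(=O)CCCCCCCCCCCCC)CC2(C)C)C(C)(C)C1 | target

**Step count**
Total: 19 steps. Longest linear sequence: 10 steps (steps 10 to 17, then 18 and 19).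

**Steps most likely to fail**

Step 6. Transmetalation onto the alkenylpalladium triflate, flanked on both sides, may be slow, so that the bromide is consumed by nickel-mediated homo-coupling and protodehalogenation. The fallback replaces the reductive union by a Stille coupling with a preformed nucleophile and sets out from 5. Hydrostannylation of 5 (Bu3SnH, PdCl2(PPh3)2 cat., THF, 0 °C) should give (2E,4E)-3-methyl-5-(tributylstannyl)penta-2,4-dien-1-ol F1. MnO2 oxidation should give (2E,4E)-3-methyl-5-(tributylstannyl)penta-2,4-dienal F2. Olefination with 10 (from 9, as in step 5) should give ethyl (2E,4E,6E,8E)-3,7-dimethyl-9-(tributylstannyl)nona-2,4,6,8-tetraenoate F3. F3 and 4 are then coupled with Pd2(dba)3, AsPh3, NMP, 60 °C, and the route is rejoined at 12.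

Step 11. Hydrogen abstraction at the doubly allylic C6–H and peroxyl radical addition to the dienenitrile may compete with oxidation at C3. The fallback moves the oxidation to the C13 stage, where the side chain is a simple alkene, and sets out from 16. Ketalisation (ethylene glycol, HC(OEt)3, p-TsOH cat., rt) should give (±)-2-methyl-2-[(E)-2-(2,6,6-trimethylcyclohex-2-en-1-yl)ethenyl]-1,3-dioxolane F4. Oxidation with CrO3·3,5-dimethylpyrazole (CH2Cl2, −20 °C) should give (±)-3,5,5-trimethyl-4-[(E)-2-(2-methyl-1,3-dioxolan-2-yl)ethenyl]cyclohex-2-en-1-one F5. LiBH(s-Bu)3 at −78 °C should give rac-(1R,4R)-3,5,5-trimethyl-4-[(E)-2-(2-methyl-1,3-dioxolan-2-yl)ethenyl]cyclohex-2-en-1-ol F6. Mild hydrolysis (PPTS, acetone/H2O) should give rac-(E)-4-[(1R,4R)-4-hydroxy-2,6,6-trimethylcyclohex-2-en-1-yl]but-3-en-2-one F7. Olefination of F7 with 18 (from 17, as in step 10) rejoins the route at 21.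

Step 13. The two diastereomeric esters may co-elute, so that the enantiomers are not parted. The fallback is an enzymatic kinetic resolution and sets out from 21. Burkholderia cepacia lipase with vinyl acetate in t-BuOMe at rt, run to about half conversion, acylates one enantiomer, and alcohol and acetate are separated by chromatography. If the (3R,6R) enantiomer is the one acylated, it is obtained as (1R,4R)-4-[(1E,3E)-4-cyano-3-methylbuta-1,3-dien-1-yl]-3,5,5-trimethylcyclohex-2-en-1-yl acetate F8. If the enzyme takes the other enantiomer, the recovered alcohol is enantiopure (3R,6R)-21. Either fraction is treated with i-Bu2AlH and wet SiO2 as in step 14, which also removes the acetate, and the route is rejoined at 24.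

**Further compounds**
F1 | step 6 | (2E,4E)-3-methyl-5-(tributylstannyl)penta-2,4-dien-1-ol | CCCC[Sn](CCCC)(CCCC)/C=C/C(C)=C/CO
F2 | step 6 | (2E,4E)-3-methyl-5-(tributylstannyl)penta-2,4-dienal | CCCC[Sn](CCCC)(CCCC)/C=C/C(C)=C/C=O
F3 | step 6 | ethyl (2E,4E,6E,8E)-3,7-dimethyl-9-(tributylstannyl)nona-2,4,6,8-tetraenoate | CCCC[Sn](CCCC)(CCCC)/C=C/C(C)=C/C=C/C(C)=C/C(=O)OCC
F4 | step 11 | (±)-2-methyl-2-[(E)-2-(2,6,6-trimethylcyclohex-2-en-1-yl)ethenyl]-1,3-dioxolane | CC1(/C=C/C2C(C)=CCCC2(C)C)OCCO1
F5 | step 11 | (±)-3,5,5-trimethyl-4-[(E)-2-(2-methyl-1,3-dioxolan-2-yl)ethenyl]cyclohex-2-en-1-one | CC1(/C=C/C2C(C)=CC(=O)CC2(C)C)OCCO1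
F6 | step 11 | rac-(1R,4R)-3,5,5-trimethyl-4-[(E)-2-(2-methyl-1,3-dioxolan-2-yl)ethenyl]cyclohex-2-en-1-ol | CC1(/C=C/[C@H]2C(C)=C[C@H](O)CC2(C)C)OCCO1
F7 | step 11 | rac-(E)-4-[(1R,4R)-4-hydroxy-2,6,6-trimethylcyclohex-2-en-1-yl]but-3-en-2-one | CC(=O)/C=C/[C@H]1C(C)=C[C@H](O)CC1(C)C
F8 | step 13 | (1R,4R)-4-[(1E,3E)-4-cyano-3-methylbuta-1,3-dien-1-yl]-3,5,5-trimethylcyclohex-2-en-1-yl acetate | N#C/C=C(C)/C=C/[C@H]1C(C)=C[C@H](OC(C)=O)CC1(C)C
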